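The isoflavone is cut at C3–C1′, between the pyranone (ring C) and ring B. Ring B carries C3′-OH, C4′-OMe and C5′-OMe, with C1′ meta to the hydroxyl. This is the retron of a masked o-benzoquinone whose carbonyl is C3′, whose dimethyl ketal is C4′ and whose enone β-carbon is C1′. Dearomatising cheap 2,3-dimethoxyphenol therefore turns the one ring position that electrophilic substitution never reaches into an electrophile. The nucleophilic α-carbon of an o-hydroxyaryl enaminone (future C3) adds there. Loss of methanol rearomatises ring B with its free 3′-OH, and loss of dimethylamine closes ring C, all in one flask. Benzyl ethers at O5/O7 fix the 8-methoxy regiochemistry.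

Key step: step 4

Assumption: the target has no stereocentre, stereogenic axis or configurationally defined double bond. It is achiral, so no enantiocontrol is required. Compounds 1 and 5 are taken as catalogue chemicals.

Step 1
Reactants: 1 1-[4,6-bis(benzyloxy)-2-hydroxyphenyl]ethan-1-one
Product: 2 1-[4,6-bis(benzyloxy)-2-hydroxy-3-iodophenyl]ethan-1-one
Conditions: NIS (1.05 equiv), TFA (cat.), MeCN, 0 °C to rt
Reagents that add atoms: N-iodosuccinimide, O=C1CCC(=O)N1I
Why: Electrophilic aromatic iodination (SEAr) should occur at C3, ortho to the free phenol and para to the C6 benzyloxy group, because C5 is screened by two flanking benzyloxy groups; this is the site preference typical of 2-hydroxy-4,6-dialkoxyacetophenones.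

Step 2
Reactants: 2 1-[4,6-bis(benzyloxy)-2-hydroxy-3-iodophenyl]ethan-1-one
Product: 3 1-[4,6-bis(benzyloxy)-2-hydroxy-3-methoxyphenyl]ethan-1-one
Conditions: NaOMe (6 equiv), CuI (0.3 equiv), DMF–MeOH, 110 °C; aq. HCl work-up
Reagents that add atoms: sodium methoxide, [Na+].[O-]C
Why: Ullmann-type copper-catalysed methoxylation of an ortho-iodophenolate is the reaction type used to turn ortho-halophenols into guaiacols; benzyl ethers are inert to methoxide and the ketone is shielded within the chelated phenolate.

Step 3
Reactants: 3 1-[4,6-bis(benzyloxy)-2-hydroxy-3-methoxyphenyl]ethan-1-one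
Product: 4 (E)-1-[4,6-bis(benzyloxy)-2-hydroxy-3-methoxyphenyl]-3-(dimethylamino)prop-2-en-1-one
Conditions: DMF-DMA (3 equiv), toluene, 95 °C
Reagents that add atoms: N,N-dimethylformamide dimethyl acetal, COC(OC)N(C)C
Why: In this formamide-acetal condensation (enaminone synthesis) the methyl ketone condenses with loss of two methanol, the E push–pull alkene is the thermodynamic product, and the chelated, hindered phenol should resist O-methylation.

Step 4
Reactants: 4 (E)-1-[4,6-bis(benzyloxy)-2-hydroxy-3-methoxyphenyl]-3-(dimethylamino)prop-2-en-1-one; 5 2,3-dimethoxyphenol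
Product: 8 5,7-bis(benzyloxy)-3-(3-hydroxy-4,5-dimethoxyphenyl)-8-methoxy-4H-chromen-4-one (5,7-di-O-benzylisoirigenin), via masked o-benzoquinone 6 (not isolated), via α-aryl enaminone 7 (not isolated)
Conditions: (i) 5 (1.6 equiv), PhI(OAc)2 (1.5 equiv), MeOH, 0 °C, 20 min; (ii) 4 (1.0 equiv), MeOH–CH2Cl2, 0 to 45 °C; (iii) concentrate, AcOH, 60 °C
Reagents that add atoms: methanol, CO (supplies the second ketal methoxy group of 6; one of the two ketal methoxy groups stays as the C4′ methoxy group)
Why: Proposed new method: PhI(OAc)2 in methanol dearomatises phenol 5 at its methoxy-bearing C2 to ketal 6, whose only unsubstituted enone β-carbon (C3 of the dienone, the future C1′) is attacked by the enamine-type α-carbon of 4 in a Michael addition assisted by the released acetic acid; proton loss restores the enaminone, and 1,4-elimination of one ketal methoxy group as methanol rearomatises ring B to give 7. The closest known reaction types are the Michael addition–aromatisation of indoles, electron-rich arenes and thiols on masked o-benzoquinones, the Nenitzescu-type C-attack of enaminones on quinones, and the C–H functionalisation/chromone annulation of o-hydroxyaryl enaminones; 7 is also the intermediate type through which deoxybenzoins pass to isoflavones with DMF-DMA. Ring C closes by 6-endo-trig oxa-Michael attack of the free ortho hydroxyl of ring A on the aminomethine carbon, followed by expulsion of dimethylamine (addition–elimination). No stereocentre survives, because the sp3 carbon created in the Michael step is planarised on aromatisation. Site selectivity on 6 is required and has three supports: the δ-carbon C5 is blocked by its methoxy group and its adduct cannot aromatise, the corresponding carbon is the established point of attack in the parent 3-methoxy-o-benzoquinone, and the absence of strong acid keeps the ketal from ionising to a phenoxenium-type cation that would react para to oxygen. The oxidant is consumed before the oxidisable guaiacol-type phenol 4 enters (5 in slight excess), acetic acid traps the liberated amine, and the benzyl ether on the other ortho oxygen of ring A leaves only the hydroxyl next to the methoxy group for closure, which secures the 8-methoxy isomer.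

Step 5
Reactants: 8 5,7-bis(benzyloxy)-3-(3-hydroxy-4,5-dimethoxyphenyl)-8-methoxy-4H-chromen-4-one
Product: 9 isoirigenin, 5,7-dihydroxy-3-(3-hydroxy-4,5-dimethoxyphenyl)-8-methoxy-4H-chromen-4-one
Conditions: H2 (1 atm), 10% Pd/C, EtOAc–MeOH, rt, stopped after uptake of 2 equiv H2
Reagents that add atoms: none
Why: Heterogeneous catalytic hydrogenolysis cleaves the two benzylic C–O bonds faster than it saturates the trisubstituted vinylogous-ester C2=C3 bond, so ring C, the three methyl ethers and the phenols should remain untouched.

Compound list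
1 | 1-[4,6-bis(benzyloxy)-2-hydroxyphenyl]ethan-1-one | CC(=O)c1c(O)cc(OCc2ccccc2)cc1OCc1ccccc1 | starting material
2 | 1-[4,6-bis(benzyloxy)-2-hydroxy-3-iodophenyl]ethan-1-one | CC(=O)c1c(O)c(I)c(OCc2ccccc2)cc1OCc1ccccc1 | intermediate
3 | 1-[4,6-bis(benzyloxy)-2-hydroxy-3-methoxyphenyl]ethan-1-one | CC(=O)c1c(O)c(OC)c(OCc2ccccc2)cc1OCc1ccccc1 | intermediate
4 | (E)-1-[4,6-bis(benzyloxy)-2-hydroxy-3-methoxyphenyl]-3-(dimethylamino)prop-2-en-1-one | CN(C)/C=C/C(=O)c1c(O)c(OC)c(OCc2ccccc2)cc1OCc1ccccc1 | intermediate
5 | 2,3-dimethoxyphenol | COc1cccc(O)c1OC | starting material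
6 | 5,6,6-trimethoxycyclohexa-2,4-dien-1-one (masked o-benzoquinone, not isolated) | COC1=CC=CC(=O)C1(OC)OC | intermediate
7 | 1-[4,6-bis(benzyloxy)-2-hydroxy-3-methoxyphenyl]-3-(dimethylamino)-2-(3-hydroxy-4,5-dimethoxyphenyl)prop-2-en-1-one (push–pull alkene, geometry not fixed, not isolated) | CN(C)C=C(c1cc(O)c(OC)c(OC)c1)C(=O)c1c(O)c(OC)c(OCc2ccccc2)cc1OCc1ccccc1 | intermediate
8 | 5,7-bis(benzyloxy)-3-(3-hydroxy-4,5-dimethoxyphenyl)-8-methoxy-4H-chromen-4-one | COc1cc(-c2coc3c(OC)c(OCc4ccccc4)cc(OCc4ccccc4)c3c2=O)cc(O)c1OC | intermediate
9 | isoirigenin | COc1cc(-c2coc3c(OC)c(O)cc(O)c3c2=O)cc(O)c1OC | target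

Total step count: 5. Longest linear sequence: 5 (1 → 2 → 3 → 4 → 8 → 9).

Steps most likely to fail

Step 4 (Proposed new method). The Michael addition may be too slow. In that case Diels–Alder self-dimerisation of the dienone, [4+2] cycloaddition of the enaminone across the diene, or ketal ionisation with attack para to oxygen could take over.
- The fallback uses known chemistry, sets out from 4 and 5, and comes back at 8.
- Enaminone 4 is iodocyclised (I2, MeOH, rt) with loss of dimethylamine to 5,7-bis(benzyloxy)-3-iodo-8-methoxy-4H-chromen-4-one F1.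
- Phenol 5 is silylated (TBSCl, imidazole, DMF) to tert-butyl(2,3-dimethoxyphenoxy)dimethylsilane F2.
- Sterically governed iridium-catalysed C–H borylation ([Ir(OMe)(cod)]2, dtbpy, B2pin2, THF, 80 °C) occurs at the only C–H without an ortho neighbour. It gives tert-butyl[2,3-dimethoxy-5-(4,4,5,5-tetramethyl-1,3,2-dioxaborolan-2-yl)phenoxy]dimethylsilane F3.
- Suzuki–Miyaura coupling of F1 with F3 (Pd(dppf)Cl2, K3PO4, dioxane–H2O, 70 °C) forms the same C3–C1′ bond. The product is 5,7-bis(benzyloxy)-3-{3-[(tert-butyldimethylsilyl)oxy]-4,5-dimethoxyphenyl}-8-methoxy-4H-chromen-4-one F4.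
- TBAF/AcOH in THF then releases 8.

Step 2. Protodeiodination, slow C–O coupling at an iodide flanked on both sides, and self-condensation of the ketone in hot methoxide may erode the conversion.
- The fallback avoids carbon–halogen chemistry altogether, sets out from 1, and comes back at 3. It also removes any dependence on the site selectivity of step 1.
- IBX (DMF, rt) can deliver oxygen only to the single free ortho position of the phenol. It gives 3-acetyl-4,6-bis(benzyloxy)cyclohexa-3,5-diene-1,2-dione F5.
- Reduction in the same pot with aqueous Na2S2O4 gives 1-[4,6-bis(benzyloxy)-2,3-dihydroxyphenyl]ethan-1-one F6.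
- MeI (1.0 equiv) and Li2CO3 in DMF should methylate the non-chelated 3-hydroxyl selectively to give 3.

Step 5. Saturation of the C2=C3 bond may accompany hydrogenolysis.
- The fallback is non-reductive, sets out from 8, and comes back at 9.
- It is a Lewis-acid debenzylation with a cation scavenger (BCl3, pentamethylbenzene, CH2Cl2, −78 °C). At this temperature the methyl ethers should not be cleaved.

Further compounds
F1 | step 4 | 5,7-bis(benzyloxy)-3-iodo-8-methoxy-4H-chromen-4-one | COc1c(OCc2ccccc2)cc(OCc2ccccc2)c2c(=O)c(I)coc12
F2 | step 4 | tert-butyl(2,3-dimethoxyphenoxy)dimethylsilane | COc1cccc(O[Si](C)(C)C(C)(C)C)c1OC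
F3 | step 4 | tert-butyl[2,3-dimethoxy-5-(4,4,5,5-tetramethyl-1,3,2-dioxaborolan-2-yl)phenoxy]dimethylsilane | COc1cc(B2OC(C)(C)C(C)(C)O2)cc(O[Si](C)(C)C(C)(C)C)c1OC
F4 | step 4 | 5,7-bis(benzyloxy)-3-{3-[(tert-butyldimethylsilyl)oxy]-4,5-dimethoxyphenyl}-8-methoxy-4H-chromen-4-one | COc1cc(-c2coc3c(OC)c(OCc4ccccc4)cc(OCc4ccccc4)c3c2=O)cc(O[Si](C)(C)C(C)(C)C)c1OC
F5 | step 2 | 3-acetyl-4,6-bis(benzyloxy)cyclohexa-3,5-diene-1,2-dione | CC(=O)C1=C(OCc2ccccc2)C=C(OCc2ccccc2)C(=O)C1=O
F6 | step 2 | 1-[4,6-bis(benzyloxy)-2,3-dihydroxyphenyl]ethan-1-one | CC(=O)c1c(O)c(O)c(OCc2ccccc2)cc1OCc1ccccc1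
F0 | step 5 | none | none
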